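**Retrosynthetic overview**
- The target comes from a 13-membered hydroxy ester by ester→CHO reduction, O-acetylation and desilylation. The macrocycle, the only ring of the target, is closed last by ring-closing metathesis at C8=C9.
- The metathesis diene is cut at C1–C2: an (E)-allylbarium made from (R)-linalool (supplies C2–C8 and the C7 stereocentre) adds at its α-carbon to an α-quaternary aldehyde (C1, C9–C13).
- That aldehyde/vinyl fragment comes from a Grob-type fragmentation of a γ-stannyl cyclohexanol. The six-membered ring C13–C1–C9–C10–C11–C12 is cut at C1–C9, giving CHO (C1) and vinyl (C9) in one step.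
- The cyclohexane comes, via an epoxide, from a catalytic enantioselective bromolactonisation that breaks the mirror symmetry of an achiral cyclohexa-2,5-diene acid and sets C13 and C10 together.
- The diene acid comes from Birch reductive methylation of 4-isopropylbenzoic acid (CO2H is the future CHO). Ring order: arene-derived carbocycle first (later fragmented), 13-membered ring last.

Locants (target): C1 = CH(OAc); C2; C3(CH3)=C4; C5; C6; C7(CH3)(OH); C8=C9; C10(i-Pr); C11; C12; C13(CH3)(CHO).

Assumption: in step 1 iodomethane enters anti to the 4-isopropyl group (CH3 trans to i-Pr); this selectivity is not documented for this substrate and is expected to be modest, so the minor cis acid is removed by crystallisation.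

**Step 1**
Reactants: 1 4-(propan-2-yl)benzoic acid (cuminic acid)
Product: 3 trans-1-methyl-4-(propan-2-yl)cyclohexa-2,5-diene-1-carboxylic acid (CH3 trans to i-Pr; achiral), via dilithium dienediolate 2 (not isolated)
Conditions: Li (3.5 equiv), NH3(l)/THF, −78 °C; MeI (3 equiv), −78 °C → rt; 1 M HCl; recrystallise
Reagents that add atoms: iodomethane, CI
Why: Birch reduction–alkylation of a benzoic acid gives the cross-conjugated dienediolate 2 (protonated para by NH3), which is C-methylated at the carboxyl-bearing carbon to form the quaternary centre, the electrophile entering anti to the isopropyl group so that the C13/C10 relative configuration is fixed in an achiral product.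

**Step 2**
Reactants: 3 trans-1-methyl-4-(propan-2-yl)cyclohexa-2,5-diene-1-carboxylic acid
Product: 5 methyl (1S,2S,5R,6R)-2-methyl-5-(propan-2-yl)-7-oxabicyclo[4.1.0]hept-3-ene-2-carboxylate, via bromo-β-lactone 4 (not isolated)
Conditions: NBS (1.1 equiv), (DHQD)2PHAL (10 mol%; (DHQ)2PHAL if the sense of induction is opposite), toluene/CH2Cl2, −40 °C, dark; then MeOH, K2CO3 (3 equiv), 0 °C → rt
Reagents that add atoms: methanol, CO (N-bromosuccinimide, O=C1CCC(=O)N1Br, puts bromine into 4 only)
Why: Cinchona-alkaloid-catalysed enantioselective bromolactonisation picks one of the two enantiotopic olefins (Br+ on the face anti to CO2H and i-Pr, carboxylate closing trans to it) and thereby sets the absolute configuration of C13 and C10 in one event, after which methoxide opens the lactone and the freed alkoxide displaces the trans bromide to give the cis epoxy ester (a γ-lactone regioisomer would converge to the same epoxide).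

**Step 3**
Reactants: 5 methyl (1S,2S,5R,6R)-2-methyl-5-(propan-2-yl)-7-oxabicyclo[4.1.0]hept-3-ene-2-carboxylate
Product: 6 methyl (1S,2S,5S,6R)-2-methyl-5-(propan-2-yl)-7-oxabicyclo[4.1.0]heptane-2-carboxylate
Conditions: H2 (1 atm), PtO2 (5 mol%), EtOAc, rt
Reagents that add atoms: none
Why: Heterogeneous hydrogenation of the remaining cis-disubstituted ring olefin creates no stereocentre and leaves the isolated epoxide and ester alone, platinum being chosen because it does not migrate the double bond towards the C10 stereocentre.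

**Step 4**
Reactants: 6 methyl (1S,2S,5S,6R)-2-methyl-5-(propan-2-yl)-7-oxabicyclo[4.1.0]heptane-2-carboxylate
Product: 7 methyl (1S,2R,3S,4S)-2-hydroxy-1-methyl-4-(propan-2-yl)-3-[(tributylstannyl)methyl]cyclohexane-1-carboxylate
Conditions: Bu3SnCH2I (2 equiv), n-BuLi (2 equiv), THF, −78 °C; BF3·OEt2 (2 equiv); then 6, −78 °C; aq. NaHCO3
Reagents that add atoms: (iodomethyl)tributylstannane, CCCC[Sn](CCCC)(CCCC)CI
Why: BF3-promoted organolithium epoxide opening (anti SN2) should occur at the epoxide carbon remote from the quaternary centre (the other is neopentyl and inductively deactivated by CO2Me), from the face opposite both the oxygen and the neighbouring isopropyl group, and the two new centres are erased in step 5.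

**Step 5**
Reactants: 7 methyl (1S,2R,3S,4S)-2-hydroxy-1-methyl-4-(propan-2-yl)-3-[(tributylstannyl)methyl]cyclohexane-1-carboxylate
Product: 8 methyl (2S,5S)-2-formyl-2-methyl-5-(propan-2-yl)hept-6-enoate
Conditions: Pb(OAc)4 (1.2 equiv), CH2Cl2, 0 °C → rt
Reagents that add atoms: none
Why: Oxidative Grob-type fragmentation of a γ-stannyl alcohol: the lead alkoxide fragments heterolytically with the C–Sn bond as electron donor, cutting the ring C1–C9 bond to give the non-enolisable aldehyde and the terminal vinyl group already differentiated, with C13 and C10 untouched.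

**Step 6**
Reactants: 9 (R)-linalool
Product: 10 triethyl{[(3R)-3,7-dimethylocta-1,6-dien-3-yl]oxy}silane
Conditions: Et3SiOTf, 2,6-lutidine, CH2Cl2, −78 → 0 °C
Reagents that add atoms: triethylsilyl trifluoromethanesulfonate, CC[Si](CC)(CC)OS(=O)(=O)C(F)(F)F
Why: Silyl triflate silylation of the tertiary alcohol removes the acidic proton for the organobarium step and later blocks hydroxyl-assisted catalyst loading at this vinyl group; the C7 stereocentre is taken from the chiral pool.

**Step 7**
Reactants: 10 triethyl{[(3R)-3,7-dimethylocta-1,6-dien-3-yl]oxy}silane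
Product: 11 (2E,6R)-2,6-dimethyl-6-[(triethylsilyl)oxy]octa-2,7-dien-1-ol
Conditions: SeO2 (0.3 equiv), t-BuOOH (2 equiv), CH2Cl2, 0 °C → rt
Reagents that add atoms: selenium dioxide, O=[Se]=O, re-oxidised by tert-butyl hydroperoxide, CC(C)(C)OO (terminal oxygen source)
Why: Riley allylic oxidation (ene then [2,3]-shift) is selective for the (E)-methyl of a gem-dimethyl trisubstituted olefin, giving the E-allylic alcohol, while the vinyl group has no allylic hydrogen.

**Step 8**
Reactants: 11 (2E,6R)-2,6-dimethyl-6-[(triethylsilyl)oxy]octa-2,7-dien-1-ol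
Product: 13 (3R,6E)-8-chloro-3,7-dimethyl-3-[(triethylsilyl)oxy]octa-1,6-diene, via allylic mesylate 12 (not isolated)
Conditions: MsCl, LiCl, 2,4,6-collidine, DMF, 0 °C
Reagents that add atoms: lithium chloride, [Li+].[Cl-] (methanesulfonyl chloride, CS(=O)(=O)Cl, adds atoms to 12 only)
Why: In situ mesylation and SN2 chloride exchange converts the primary allylic alcohol to the chloride without allylic transposition or loss of E geometry.

**Step 9**
Reactants: 8 methyl (2S,5S)-2-formyl-2-methyl-5-(propan-2-yl)hept-6-enoate; 13 (3R,6E)-8-chloro-3,7-dimethyl-3-[(triethylsilyl)oxy]octa-1,6-diene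
Product: 15 methyl (2S,5S)-2-[(1S,3E,7R)-1-hydroxy-3,7-dimethyl-7-[(triethylsilyl)oxy]nona-3,8-dien-1-yl]-2-methyl-5-(propan-2-yl)hept-6-enoate, via allylbarium chloride 14 (not isolated)
Conditions: BaI2, lithium biphenylide (2 equiv), THF, rt (activated barium); 13 (1.3 equiv), −78 °C; 8, −78 °C; NH4Cl(aq) at −78 °C
Reagents that add atoms: none
Why: Allylbarium reagents add to aldehydes at the α-carbon with retention of olefin geometry, giving the linear E-homoallylic alcohol, and a barium chelate between the aldehyde and ester carbonyls should direct attack to the face flanked by the small CH3 (Cram-chelate model) to give (1S) with OH syn to the ester; any antipodal 8 becomes a diastereomer here.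

**Step 10**
Reactants: 15 methyl (2S,5S)-2-[(1S,3E,7R)-1-hydroxy-3,7-dimethyl-7-[(triethylsilyl)oxy]nona-3,8-dien-1-yl]-2-methyl-5-(propan-2-yl)hept-6-enoate
Product: 16 methyl (1S,2S,4E,8R,9E,11S)-2-hydroxy-1,4,8-trimethyl-11-(propan-2-yl)-8-[(triethylsilyl)oxy]cyclotrideca-4,9-diene-1-carboxylate
Conditions: second-generation Hoveyda–Grubbs catalyst, RuCl2(H2IMes)(=CH-C6H4-2-OiPr) (10 mol%), toluene (1 mM), 80 °C, argon sparge
Reagents that add atoms: none
Why: Ring-closing metathesis: the carbene loads at the less hindered C10 vinyl group and closes onto the vinyl of the silylated carbinol with loss of ethene, the silyl ether suppressing the hydroxyl-assisted loading at C8 that would lead to five-ring closure onto the trisubstituted olefin, and the olefin flanked by a quaternary and a tertiary centre forms E.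

**Step 11**
Reactants: 16 methyl (1S,2S,4E,8R,9E,11S)-2-hydroxy-1,4,8-trimethyl-11-(propan-2-yl)-8-[(triethylsilyl)oxy]cyclotrideca-4,9-diene-1-carboxylate
Product: 17 (1S,2S,4E,8R,9E,11S)-2-hydroxy-1,4,8-trimethyl-11-(propan-2-yl)-8-[(triethylsilyl)oxy]cyclotrideca-4,9-diene-1-carbaldehyde
Conditions: i-Bu2AlH (2.5 equiv), CH2Cl2, −78 °C; aq. potassium sodium tartrate
Reagents that add atoms: none
Why: Low-temperature partial reduction of the ester: the first equivalent makes the neighbouring aluminium alkoxide and the second gives a chelated, hindered tetrahedral hemiacetal aluminate that survives at −78 °C and releases the aldehyde only on work-up.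

**Step 12**
Reactants: 17 (1S,2S,4E,8R,9E,11S)-2-hydroxy-1,4,8-trimethyl-11-(propan-2-yl)-8-[(triethylsilyl)oxy]cyclotrideca-4,9-diene-1-carbaldehyde
Product: 18 (1S,2S,4E,8R,9E,11S)-1-formyl-1,4,8-trimethyl-11-(propan-2-yl)-8-[(triethylsilyl)oxy]cyclotrideca-4,9-dien-2-yl acetate
Conditions: Ac2O, pyridine, DMAP (cat.), CH2Cl2, 0 °C → rt
Reagents that add atoms: acetic anhydride, CC(=O)OC(C)=O
Why: DMAP-catalysed acylation of the only free hydroxyl, the aldehyde having no α-hydrogen and therefore being unable to enolise or eliminate.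

**Step 13**
Reactants: 18 (1S,2S,4E,8R,9E,11S)-1-formyl-1,4,8-trimethyl-11-(propan-2-yl)-8-[(triethylsilyl)oxy]cyclotrideca-4,9-dien-2-yl acetate
Product: 19 CNP0106239.1, (1S,2S,4E,8R,9E,11S)-1-formyl-8-hydroxy-1,4,8-trimethyl-11-(propan-2-yl)cyclotrideca-4,9-dien-2-yl acetate
Conditions: n-Bu4NF, AcOH (1:1), THF, 0 °C → rt
Reagents that add atoms: none
Why: Fluoride cleavage of the tertiary silyl ether, buffered with acetic acid so that the acetate and aldehyde survive and the tertiary allylic alcohol is not ionised.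

**Compound list**
1 | 4-(propan-2-yl)benzoic acid (cuminic acid) | CC(C)c1ccc(cc1)C(=O)O | starting material
2 | dilithium [4-(propan-2-yl)cyclohexa-2,5-dien-1-ylidene]methanediolate | [Li+].[Li+].[O-]C([O-])=C1C=CC(C(C)C)C=C1 | intermediate
3 | trans-1-methyl-4-(propan-2-yl)cyclohexa-2,5-diene-1-carboxylic acid (CH3 trans to i-Pr, CO2H cis to i-Pr; achiral) | C[C@@]1(C(=O)O)C=C[C@H](C(C)C)C=C1 | intermediate
4 | (1S,4R,5S,6S)-5-bromo-1-methyl-4-(propan-2-yl)-7-oxabicyclo[4.2.0]oct-2-en-8-one | C[C@@]12C(=O)O[C@@H]1[C@@H](Br)[C@H](C(C)C)C=C2 | intermediate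
5 | methyl (1S,2S,5R,6R)-2-methyl-5-(propan-2-yl)-7-oxabicyclo[4.1.0]hept-3-ene-2-carboxylate | C[C@@]1(C(=O)OC)[C@@H]2O[C@@H]2[C@H](C(C)C)C=C1 | intermediate
6 | methyl (1S,2S,5S,6R)-2-methyl-5-(propan-2-yl)-7-oxabicyclo[4.1.0]heptane-2-carboxylate | C[C@@]1(C(=O)OC)[C@@H]2O[C@@H]2[C@H](C(C)C)CC1 | intermediate
7 | methyl (1S,2R,3S,4S)-2-hydroxy-1-methyl-4-(propan-2-yl)-3-[(tributylstannyl)methyl]cyclohexane-1-carboxylate | C[C@@]1(C(=O)OC)[C@H](O)[C@@H](C[Sn](CCCC)(CCCC)CCCC)[C@H](C(C)C)CC1 | intermediate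
8 | methyl (2S,5S)-2-formyl-2-methyl-5-(propan-2-yl)hept-6-enoate | C=C[C@H](C(C)C)CC[C@](C=O)(C)C(=O)OC | intermediate
9 | (R)-linalool, (3R)-3,7-dimethylocta-1,6-dien-3-ol | C=C[C@](C)(O)CCC=C(C)C | starting material
10 | triethyl{[(3R)-3,7-dimethylocta-1,6-dien-3-yl]oxy}silane | C=C[C@](C)(O[Si](CC)(CC)CC)CCC=C(C)C | intermediate
11 | (2E,6R)-2,6-dimethyl-6-[(triethylsilyl)oxy]octa-2,7-dien-1-ol | OC/C(C)=C/CC[C@@](C)(O[Si](CC)(CC)CC)C=C | intermediate
12 | (2E,6R)-2,6-dimethyl-6-[(triethylsilyl)oxy]octa-2,7-dien-1-yl methanesulfonate | CS(=O)(=O)OC/C(C)=C/CC[C@@](C)(O[Si](CC)(CC)CC)C=C | intermediate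
13 | (3R,6E)-8-chloro-3,7-dimethyl-3-[(triethylsilyl)oxy]octa-1,6-diene | ClC/C(C)=C/CC[C@@](C)(O[Si](CC)(CC)CC)C=C | intermediate
14 | chlorido[(2E,6R)-2,6-dimethyl-6-(triethylsilyloxy)octa-2,7-dien-1-yl]barium | Cl[Ba]C/C(C)=C/CC[C@@](C)(O[Si](CC)(CC)CC)C=C | intermediate
15 | methyl (2S,5S)-2-[(1S,3E,7R)-1-hydroxy-3,7-dimethyl-7-[(triethylsilyl)oxy]nona-3,8-dien-1-yl]-2-methyl-5-(propan-2-yl)hept-6-enoate | C=C[C@H](C(C)C)CC[C@](C)(C(=O)OC)[C@@H](O)C/C(C)=C/CC[C@@](C)(O[Si](CC)(CC)CC)C=C | intermediate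
16 | methyl (1S,2S,4E,8R,9E,11S)-2-hydroxy-1,4,8-trimethyl-11-(propan-2-yl)-8-[(triethylsilyl)oxy]cyclotrideca-4,9-diene-1-carboxylate | O[C@H]1C/C(C)=C/CC[C@@](C)(O[Si](CC)(CC)CC)/C=C/[C@H](C(C)C)CC[C@]1(C)C(=O)OC | intermediate
17 | (1S,2S,4E,8R,9E,11S)-2-hydroxy-1,4,8-trimethyl-11-(propan-2-yl)-8-[(triethylsilyl)oxy]cyclotrideca-4,9-diene-1-carbaldehyde | O[C@H]1C/C(C)=C/CC[C@@](C)(O[Si](CC)(CC)CC)/C=C/[C@H](C(C)C)CC[C@]1(C)C=O | intermediate
18 | (1S,2S,4E,8R,9E,11S)-1-formyl-1,4,8-trimethyl-11-(propan-2-yl)-8-[(triethylsilyl)oxy]cyclotrideca-4,9-dien-2-yl acetate | CC(=O)O[C@H]1C/C(C)=C/CC[C@@](C)(O[Si](CC)(CC)CC)/C=C/[C@H](C(C)C)CC[C@]1(C)C=O | intermediate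
19 | CNP0106239.1, (1S,2S,4E,8R,9E,11S)-1-formyl-8-hydroxy-1,4,8-trimethyl-11-(propan-2-yl)cyclotrideca-4,9-dien-2-yl acetate | CC(=O)O[C@H]1C/C(C)=C/CC[C@@](C)(O)/C=C/[C@H](C(C)C)CC[C@]1(C)C=O | target

**Totals**
Total step count: 13. Longest linear sequence: 10 steps (steps 1–5 and 9–13 from compound 1); the linalool branch is 3 steps before the union.

**Three steps most likely to fail**

Step 4 (stannylmethyl opening of a hindered epoxide next to an ester, feeding the fragmentation). The fallback sets out from 6 and comes back at 8, avoiding epoxide opening and tin altogether. H5IO6 in THF/H2O cleaves the epoxide to methyl (2S,5S)-2,5-diformyl-2,6-dimethylheptanoate F1. This is reduced at once with NaBH4 in MeOH (to forestall intramolecular aldolisation) to methyl (2S,5S)-2,5-bis(hydroxymethyl)-2,6-dimethylheptanoate F2. Mitsunobu thioetherification with 1-phenyl-1H-tetrazole-5-thiol (DIAD, PPh3) reacts only at the non-neopentyl hydroxymethyl and gives methyl (2S,5S)-2-(hydroxymethyl)-2,6-dimethyl-5-{[(1-phenyl-1H-tetrazol-5-yl)sulfanyl]methyl}heptanoate F3. Oxidation with (NH4)6Mo7O24/H2O2 gives methyl (2S,5S)-2-(hydroxymethyl)-2,6-dimethyl-5-{[(1-phenyl-1H-tetrazol-5-yl)sulfonyl]methyl}heptanoate F4. Julia–Kocienski methylenation (KN(SiMe3)2, 2.2 equiv, then formaldehyde from paraformaldehyde) gives methyl (2S,5S)-2-(hydroxymethyl)-2-methyl-5-(propan-2-yl)hept-6-enoate F5, and Dess–Martin oxidation returns 8.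

Step 9 (the α-selectivity of allylbarium is precedented, but the chelation control at C1 is an expectation, not a known result). The fallback sets out from 15 obtained as a C1-epimer mixture and comes back at 15 as the single (1S) epimer, replacing substrate control by reagent control. Dess–Martin periodinane (NaHCO3 buffer) gives methyl (2S,5S)-2-[(3E,7R)-3,7-dimethyl-7-[(triethylsilyl)oxy]nona-3,8-dienoyl]-2-methyl-5-(propan-2-yl)hept-6-enoate F6. This ketone has a quaternary carbon on one side and CH2 on the other, so (R)-2-methyl-CBS-oxazaborolidine with catecholborane at −78 °C should deliver the (1S) alcohol 15.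

Step 10 (hindered macrocyclic metathesis; if ruthenium loads at the C8 vinyl group, five-ring closure onto the trisubstituted olefin cleaves the chain). The fallback sets out from 15 and comes back at 16 by masking the competing olefin. Pyridinium tribromide (1.0 equiv, CH2Cl2, −78 °C) adds bromine only to the electron-rich trisubstituted olefin, giving methyl (2S,5S)-2-[(1S,7R)-3,4-dibromo-1-hydroxy-3,7-dimethyl-7-[(triethylsilyl)oxy]non-8-en-1-yl]-2-methyl-5-(propan-2-yl)hept-6-enoate F7 (anti adduct, both diastereomers). Ring-closing metathesis with the same catalyst at 40 °C gives methyl (1S,2S,8R,9E,11S)-4,5-dibromo-2-hydroxy-1,4,8-trimethyl-11-(propan-2-yl)-8-[(triethylsilyl)oxy]cyclotridec-9-ene-1-carboxylate F8. Zinc dust in EtOH/AcOH then removes the bromines by anti elimination, which restores the E-trisubstituted olefin stereospecifically and gives 16.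

**Further compounds**
F1 | step 4 | methyl (2S,5S)-2,5-diformyl-2,6-dimethylheptanoate | O=C[C@H](C(C)C)CC[C@](C=O)(C)C(=O)OC
F2 | step 4 | methyl (2S,5S)-2,5-bis(hydroxymethyl)-2,6-dimethylheptanoate | OC[C@H](C(C)C)CC[C@](CO)(C)C(=O)OC
F3 | step 4 | methyl (2S,5S)-2-(hydroxymethyl)-2,6-dimethyl-5-{[(1-phenyl-1H-tetrazol-5-yl)sulfanyl]methyl}heptanoate | c1ccccc1-n1nnnc1SC[C@H](C(C)C)CC[C@](CO)(C)C(=O)OC
F4 | step 4 | methyl (2S,5S)-2-(hydroxymethyl)-2,6-dimethyl-5-{[(1-phenyl-1H-tetrazol-5-yl)sulfonyl]methyl}heptanoate | c1ccccc1-n1nnnc1S(=O)(=O)C[C@H](C(C)C)CC[C@](CO)(C)C(=O)OC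
F5 | step 4 | methyl (2S,5S)-2-(hydroxymethyl)-2-methyl-5-(propan-2-yl)hept-6-enoate | C=C[C@H](C(C)C)CC[C@](CO)(C)C(=O)OC
F6 | step 9 | methyl (2S,5S)-2-[(3E,7R)-3,7-dimethyl-7-[(triethylsilyl)oxy]nona-3,8-dienoyl]-2-methyl-5-(propan-2-yl)hept-6-enoate | C=C[C@H](C(C)C)CC[C@](C)(C(=O)OC)C(=O)C/C(C)=C/CC[C@@](C)(O[Si](CC)(CC)CC)C=C
F7 | step 10 | methyl (2S,5S)-2-[(1S,7R)-3,4-dibromo-1-hydroxy-3,7-dimethyl-7-[(triethylsilyl)oxy]non-8-en-1-yl]-2-methyl-5-(propan-2-yl)hept-6-enoate (anti dibromide, both diastereomers) | C=C[C@H](C(C)C)CC[C@](C)(C(=O)OC)[C@@H](O)CC(C)(Br)C(Br)CC[C@@](C)(O[Si](CC)(CC)CC)C=C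
F8 | step 10 | methyl (1S,2S,8R,9E,11S)-4,5-dibromo-2-hydroxy-1,4,8-trimethyl-11-(propan-2-yl)-8-[(triethylsilyl)oxy]cyclotridec-9-ene-1-carboxylate | O[C@H]1CC(C)(Br)C(Br)CC[C@@](C)(O[Si](CC)(CC)CC)/C=C/[C@H](C(C)C)CC[C@]1(C)C(=O)OC
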